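**Retrosynthetic overview**
- The only strategic bond is quinone C3–C1′ of the side chain. It is cut so that C3, normally the nucleophilic enol carbon of the hydroxyquinone, becomes an enolonium (α-cation) equivalent, a phenyliodonium ylide, and the chain becomes a primary C21 alkylborane.
- The ylide comes from 2-hydroxy-5-methoxy-1,4-benzoquinone and PhI(OAc)2; that quinone comes from commercial 2,5-dimethoxy-1,4-benzoquinone by mono-saponification.
- The alkylborane comes from 1-heneicosene by hydroboration; the alkene is assembled as C18 + C3 from 1-bromooctadecane and allylmagnesium bromide.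
- No ring is formed: the six-membered quinone ring is bought intact.

Assumption: the target is achiral (no stereocentre, no stereogenic double bond), so it is made as the single compound drawn; the chain is read as unbranched heneicosyl (C21, target C28H48O4).

**Route**

Step 1
Reactants: 1 1-bromooctadecane; 2 allylmagnesium bromide
Product: 3 1-heneicosene
Conditions: 2 (1.3 equiv, 1 M in Et2O), Li2CuCl4 (3 mol %), THF, 0 °C → rt, 4 h; NH4Cl (aq)
Reagents that add atoms: none
Why: Kochi-type copper-catalysed Grignard coupling with an unhindered primary bromide joins C3 to C18, and because allyl transposition is degenerate only the terminal C21 alkene can form.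

Step 2
Reactants: 4 2,5-dimethoxy-1,4-benzoquinone
Product: 5 2-hydroxy-5-methoxy-1,4-benzoquinone
Conditions: NaOH (1.0 equiv, 1 M aq), THF/H2O, 0 °C → rt, N2; then 1 M HCl to pH 2
Reagents that add atoms: sodium hydroxide, [Na+].[OH-]
Why: Saponification of a vinylogous methyl ester by addition–elimination; the single equivalent of hydroxide is used up as the delocalised vinylogous carboxylate of 5 forms, and that anion resists a second attack, so hydrolysis stops at the mono stage (4 is symmetric, so there is no regiochemical issue).

Step 3
Reactants: 5 2-hydroxy-5-methoxy-1,4-benzoquinone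
Product: 6 4-methoxy-3,6-dioxo-2-(phenyliodonio)cyclohexa-1,4-dien-1-olate (phenyliodonium ylide of 5, iodine on the former C3)
Conditions: PhI(OAc)2 (1.05 equiv), CH2Cl2, 0 °C → rt, 2 h, dark; filter, wash with Et2O, use at once
Reagents that add atoms: (diacetoxyiodo)benzene, CC(=O)OI(OC(C)=O)c1ccccc1
Why: Standard iodonium ylide formation from a cyclic 1,3-dicarbonyl-type enol with a trivalent iodine diacetate; only C3 lies between the enolic C–OH and a carbonyl, so the ylide forms there and turns this normally nucleophilic carbon into an enolonium equivalent.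

Step 4
Reactants: 3 1-heneicosene; 6 phenyliodonium ylide
Product: 8 3-heneicosyl-2-hydroxy-5-methoxy-1,4-benzoquinone (target), via B-heneicosyl-9-BBN 7 (not isolated)
Conditions: 3 (1.6 equiv), 9-BBN (0.5 M in THF, 1.5 equiv), 0 °C → rt, 6 h; then 6 (1.0 equiv), PdCl2(dppf) (5 mol %), AsPh3 (10 mol %), Cs2CO3 (3 equiv), DMF/THF/H2O, rt, 12 h, degassed, dark; then 1 M HCl
Reagents that add atoms: 9-borabicyclo[3.3.1]nonane (9-BBN), B1C2CCCC1CCC2 (its boron and bicycle are carried in 7 only; one H stays in 8)
Why: Proposed new method: ylide 6 is the enolonium equivalent of hydroxyquinone 5, so zerovalent palladium can insert into its C3–I bond with loss of PhI, the hydroxide-activated primary alkyl of 7 (made anti-Markovnikov by Brown hydroboration) transmetalates, and reductive elimination forms C3–C1′; the closest known reaction types are the palladium-catalysed coupling of hydroxyquinone phenyliodonium ylides with aryl- and alkenyl-boron or -tin reagents and the B-alkyl Suzuki–Miyaura coupling of alkenyl iodides and alkenyl(phenyl)iodonium salts; no stereocentre is created.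

**Compound list**
1 | 1-bromooctadecane | CCCCCCCCCCCCCCCCCCBr | starting material
2 | allylmagnesium bromide | C=CC[Mg]Br | starting material
3 | 1-heneicosene | C=CCCCCCCCCCCCCCCCCCCC | intermediate
4 | 2,5-dimethoxy-1,4-benzoquinone | COC1=CC(=O)C(OC)=CC1=O | starting material
5 | 2-hydroxy-5-methoxy-1,4-benzoquinone | COC1=CC(=O)C(O)=CC1=O | intermediate
6 | 4-methoxy-3,6-dioxo-2-(phenyliodonio)cyclohexa-1,4-dien-1-olate | COC1=CC(=O)C([O-])=C([I+]c2ccccc2)C1=O | intermediate
7 | B-heneicosyl-9-BBN (9-heneicosyl-9-borabicyclo[3.3.1]nonane) | CCCCCCCCCCCCCCCCCCCCCB1C2CCCC1CCC2 | intermediate (not isolated)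
8 | 3-heneicosyl-2-hydroxy-5-methoxy-1,4-benzoquinone | CCCCCCCCCCCCCCCCCCCCCC1=C(O)C(=O)C=C(OC)C1=O | target

**Totals**
Total step count: 4. Longest linear sequence: 3 steps (4 → 5 → 6 → 8); the chain branch is 2 steps (1 → 3 → 8).

**Steps most likely to fail, with fallbacks**

Step 4 (the sp3 coupling onto the ylide) carries the most risk. The ylide or the liberated PhI may divert the palladium (phenyl transfer, catalyst oxidation), or alkyl transmetalation may be too slow at the temperature the ylide tolerates. The fallback is metal-free, sets out from 3 and 6, and returns at 8. Alkene 3 is hydroborated with HBCl2 made in the flask (BCl3, Et3SiH, hexane, −78 °C → rt) to give heneicosyldichloroborane F1. F1 is added to 6 in CH2Cl2 at −78 °C → rt. The ylide carbon binds the Lewis-acidic boron, and the alkyl group shifts 1,2 from boron to C3 as PhI leaves (a Hooz-type boron-ate rearrangement, known for α-diazo carbonyl compounds and sulfonium ylides). Aqueous work-up hydrolyses the boron enolate to 8.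

Step 3 may fail because a benzoquinone-derived ylide with a free ring C–H can be less stable than the naphthoquinone analogues; it may rearrange by phenyl migration to oxygen or decompose on isolation. The fallback sets out from 5 and returns at 8, and replaces the hypervalent-iodine enolonium equivalent by the α-halo one. Iodination of 5 at C3 (I2, morpholine, then HCl) gives 2-hydroxy-3-iodo-5-methoxy-1,4-benzoquinone F2, a bench-stable solid. F2 is then coupled with 7 under B-alkyl Suzuki–Miyaura conditions (PdCl2(dppf), Cs2CO3, DMF/THF/H2O, 50 °C; HCl work-up) to give 8.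

Step 2 may give mixtures of 4, 5 and 2,5-dihydroxy-1,4-benzoquinone if the poorly soluble 4 reacts unevenly. The fallback sets out from 4 and returns at 8, and moves the ether differentiation to the end. Monobromination of 4 (Br2, AcOH/NaOAc, rt) gives 3-bromo-2,5-dimethoxy-1,4-benzoquinone F3. B-alkyl Suzuki–Miyaura coupling of F3 with 7 (PdCl2(dppf), Cs2CO3, DMF/THF/H2O, rt) gives 3-heneicosyl-2,5-dimethoxy-1,4-benzoquinone F4. 70% HClO4 in dioxane at rt should then hydrolyse the methoxy group flanked by the chain, which is twisted out of conjugation and therefore the more labile vinylogous ester, to give 8.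

**Further compounds**
F1 | step 4 | heneicosyldichloroborane | CCCCCCCCCCCCCCCCCCCCCB(Cl)Cl
F2 | step 3 | 2-hydroxy-3-iodo-5-methoxy-1,4-benzoquinone | COC1=CC(=O)C(O)=C(I)C1=O
F3 | step 2 | 3-bromo-2,5-dimethoxy-1,4-benzoquinone | COC1=CC(=O)C(OC)=C(Br)C1=O
F4 | step 2 | 3-heneicosyl-2,5-dimethoxy-1,4-benzoquinone | CCCCCCCCCCCCCCCCCCCCCC1=C(OC)C(=O)C=C(OC)C1=O
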